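Feature (benzofuran numbering; ring A = benzene ring, ring B = dihydrofuran ring): in ring A the oxygens on C7a (O1) and C6 and the unsubstituted C4–H alternate, so C7a–C7–C6–C5–C4 reads as a folded 1,3,5-tricarbonyl chain; O1 also belongs to ring B, so ring B can exist first as the cyclic enol ether of that chain.
Cuts: C3a–C4 (ring A opens to a methoxymethylene ketone on a 2-alkylidene tetrahydrofuran), then C4–C5 (a formyl carbon), then C7–C7a (methyl ketone enolate plus γ-lactone), then C2–C3 (crotylation of the aryl aldehyde).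
Forward: C2–C3 is made first and ring B is closed as the trans lactone; hex-5-en-2-one then brings C7, C6, C5 and the allyl group, loss of water locks O1 on C7a, C4 is added, and ring A is closed last.
Because C4 arrives after O1 is locked, an open tricarbonyl chain with a free C7a enol never exists on the way to the precursor, so closure to a γ-pyranone has no opening there.
Stereochemistry: C2 and C3 both come from one catalytic enantioselective anti crotylboration (chair transition state for the relative configuration, chiral phosphoric acid for the absolute one); anti becomes trans in ring B, and neither centre is acidic or ionised afterwards.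
Key step: step 7

Assumption: the facial sense of the phosphoric acid is carried over from simple aromatic aldehydes, where the (R)-acid sends the allyl unit to the Re face; the (S)-acid is therefore specified for Si-face attack, and the antipodal acid would be used if the trimethoxy substrate behaved otherwise.

Step 1
Reactants: 1 3,4,5-trimethoxybenzaldehyde; 2 (E)-crotylboronic acid pinacol ester
Product: 4 (1S,2S)-2-methyl-1-(3,4,5-trimethoxyphenyl)but-3-en-1-ol, via pinacol borate 3 (not isolated)
Conditions: (S)-TRIP, (S)-3,3'-bis(2,4,6-triisopropylphenyl)-1,1'-binaphthyl-2,2'-diyl hydrogen phosphate (5 mol %), 4 Å MS, toluene, −30 °C; aqueous work-up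
Reagents that add atoms: none
Why: Phosphoric-acid-catalysed asymmetric crotylboration: the (E)-boronate reacts through a closed chair (Zimmerman–Traxler) transition state that turns E geometry into the anti C2/C3 relation, while the (S)-acid, bound to a boronate oxygen and the formyl hydrogen, exposes the Si face of 1 and so sets 1S,2S.

Step 2
Reactants: 4 (1S,2S)-2-methyl-1-(3,4,5-trimethoxyphenyl)but-3-en-1-ol
Product: 6 (1S,2S)-2-methyl-1-(3,4,5-trimethoxyphenyl)butane-1,4-diol, via bis-boryl adduct 5 (not isolated)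
Conditions: 9-BBN (2.2 equiv), THF, 0 to 23 °C; then NaOH, H2O2, H2O, 0 to 23 °C
Reagents that add atoms: hydrogen peroxide, OO
Why: Hydroboration–oxidation with the bulky 9-BBN places boron only on the terminal alkene carbon (the free hydroxyl merely consumes one equivalent as its borinate), and oxidation with retention gives the primary alcohol without touching either stereocentre.

Step 3
Reactants: 6 (1S,2S)-2-methyl-1-(3,4,5-trimethoxyphenyl)butane-1,4-diol
Product: 8 (4S,5S)-4-methyl-5-(3,4,5-trimethoxyphenyl)dihydrofuran-2(3H)-one, via lactol 7 (not isolated)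
Conditions: TEMPO (2,2,6,6-tetramethylpiperidin-1-oxyl, 10 mol %), PhI(OAc)2 (2.5 equiv), CH2Cl2, 23 °C
Reagents that add atoms: none
Why: TEMPO/PhI(OAc)2 oxidative lactonisation of a 1,4-diol: the oxoammonium species takes the unhindered primary carbinol first, the secondary hydroxyl closes onto the new carbonyl to give lactol 7, and a second oxidation gives the γ-lactone in which the anti pair has become trans.

Step 4
Reactants: 8 (4S,5S)-4-methyl-5-(3,4,5-trimethoxyphenyl)dihydrofuran-2(3H)-one; 9 hex-5-en-2-one
Product: 12 (1E)-1-[(4S,5S)-4-methyl-5-(3,4,5-trimethoxyphenyl)dihydrofuran-2(3H)-ylidene]hex-5-en-2-one, via lithium enolate 10 (not isolated), via hemiketal 11 (not isolated)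
Conditions: 9 (2.5 equiv), LiN(iPr)2 (2.4 equiv), THF, −78 °C; 8, −78 to −40 °C; AcOH; crude 11, TsOH·H2O (cat.), 4 Å MS, CH2Cl2, 23 °C
Reagents that add atoms: none
Why: Crossed Claisen-type acylation of the kinetic, methyl-side enolate 10 by the lactone carbonyl forms C7–C7a and stops at hemiketal 11, and acid-catalysed dehydration then gives the conjugated exocyclic vinylogous ester rather than the unconjugated endocyclic enol ether, the E isomer being preferred because it keeps the O1 and carbonyl dipoles apart.

Step 5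
Reactants: 12 (1E)-1-[(4S,5S)-4-methyl-5-(3,4,5-trimethoxyphenyl)dihydrofuran-2(3H)-ylidene]hex-5-en-2-one
Product: 14 (3Z)-3-(hydroxymethylidene)-1-[(2E,4S,5S)-4-methyl-5-(3,4,5-trimethoxyphenyl)dihydrofuran-2(3H)-ylidene]hex-5-en-2-one, via lithium dienolate 13 (not isolated)
Conditions: LiN(iPr)2 (1.1 equiv), THF, −78 °C; HCO2CH2CF3 (2 equiv), −78 °C; AcOH, −78 °C; crude product used at once
Reagents that add atoms: 2,2,2-trifluoroethyl formate, O=COCC(F)(F)F
Why: Kinetic deprotonation of a vinylogous ester takes the α′ hydrogen at C5 (Stork–Danheiser regiochemistry) and not the γ hydrogen at C3a, and the activated formate transfers its formyl group to such kinetic lithium enolates at −78 °C (crossed Claisen formylation), so C4 arrives on C5 only.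

Step 6
Reactants: 14 (3Z)-3-(hydroxymethylidene)-1-[(2E,4S,5S)-4-methyl-5-(3,4,5-trimethoxyphenyl)dihydrofuran-2(3H)-ylidene]hex-5-en-2-one
Product: 15 (3E)-3-(methoxymethylidene)-1-[(2E,4S,5S)-4-methyl-5-(3,4,5-trimethoxyphenyl)dihydrofuran-2(3H)-ylidene]hex-5-en-2-one
Conditions: Me2SO4 (1.3 equiv), K2CO3 (2 equiv), acetone, 23 °C
Reagents that add atoms: dimethyl sulfate, COS(=O)(=O)OC
Why: O-alkylation of a β-keto aldehyde enolate: with potassium as counter-ion and the hard electrophile Me2SO4 the exposed aldehyde-derived oxygen is methylated, as in the standard preparation of alkoxymethylene ketones and β-methoxyacrylates, and the E enol ether with OMe turned away from C6 should result.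

Step 7
Reactants: 15 (3E)-3-(methoxymethylidene)-1-[(2E,4S,5S)-4-methyl-5-(3,4,5-trimethoxyphenyl)dihydrofuran-2(3H)-ylidene]hex-5-en-2-one
Product: 20 (2S,3S)-5-allyl-3-methyl-2-(3,4,5-trimethoxyphenyl)-2,3-dihydrobenzofuran-6-ol, via potassium trienolate 16 (not isolated), via methoxy dienolate 17 (not isolated), via cyclohexadienone 18 (not isolated), via potassium phenoxide 19 (not isolated)
Conditions: KOtBu (2.0 equiv), THF–tBuOH (5:1), 0.02 M, argon, 0 to 50 °C; then 1 M HCl, 0 °C
Reagents that add atoms: none
Why: Proposed new method: KOtBu reversibly removes a C3a proton, the only one that C6=O activates (vinylogously, through C7=C7a) because C5 carries no hydrogen, and gives trienolate 16, a 3-oxidohexatriene C3a=C7a–C7=C6(O−)–C5=C4 in which C7–C7a is formally single and in which proton exchange at C7 through tBuOH lets C6–C7 turn as well, so that the coiled form is open to either alkene geometry of 15. Ring A closes by a disrotatory 6π electrocyclisation, formally a 6-endo-trig attack of the nucleophilic terminus C3a on the oxygen-bearing terminus C4, with hydrogen at both inward positions, and this makes the C3a–C4 bond of 17. The C5=C6 enolate of 17 expels methoxide from C4 (E1cB), dienone 18 gives up its C3a proton to form phenoxide 19, the gain of aromaticity makes the sequence irreversible, and acid frees 20. The closest known reaction types are the base-induced aldol aromatisation of open poly-β-carbonyl chains to resorcinols, the Staunton–Weinreb annulation (a γ-carbanion adds to a β-methoxy enone and methanol is lost) and the easy ring closure of 3-oxidohexatrienes, but none has been shown with the γ-carbon of a 2-acylmethylene tetrahydrofuran as nucleophile. No lasting stereocentre is formed, since the transient centres C3a and C4 vanish on aromatisation, while C2 and C3 bear no acidic hydrogen and the C2–O1 bond stays intact. The selectivity needed is deprotonation at C3a rather than at the doubly allylic CH2 on C5, and the substrate secures it because the anion of that CH2 sits on the α-carbon of the enone and cannot reach the C6 oxygen, so it is far less favoured than the vinylogous enolate that drains irreversibly into the arene.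

Compound list
1 | 3,4,5-trimethoxybenzaldehyde | COc1cc(C=O)cc(OC)c1OC | starting material
2 | (E)-crotylboronic acid pinacol ester | C/C=C/CB1OC(C)(C)C(C)(C)O1 | starting material
3 | 2-{[(1S,2S)-2-methyl-1-(3,4,5-trimethoxyphenyl)but-3-en-1-yl]oxy}-4,4,5,5-tetramethyl-1,3,2-dioxaborolane (pinacol borate of 4) | CC1(C)OB(O[C@H](c2cc(OC)c(OC)c(OC)c2)[C@H](C=C)C)OC1(C)C | intermediate
4 | (1S,2S)-2-methyl-1-(3,4,5-trimethoxyphenyl)but-3-en-1-ol | O[C@H](c1cc(OC)c(OC)c(OC)c1)[C@H](C=C)C | intermediate
5 | bis-boryl adduct of 4 (9-borabicyclo[3.3.1]nonan-9-yl on the benzylic oxygen and on the terminal carbon) | C1CC2CCCC(C1)B2O[C@H](c1cc(OC)c(OC)c(OC)c1)[C@H](CCB1C2CCCC1CCC2)C | intermediate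
6 | (1S,2S)-2-methyl-1-(3,4,5-trimethoxyphenyl)butane-1,4-diol | O[C@H](c1cc(OC)c(OC)c(OC)c1)[C@H](CCO)C | intermediate
7 | (4S,5S)-4-methyl-5-(3,4,5-trimethoxyphenyl)tetrahydrofuran-2-ol (lactol, both anomers) | O1[C@H](c2cc(OC)c(OC)c(OC)c2)[C@H](CC1O)C | intermediate
8 | (4S,5S)-4-methyl-5-(3,4,5-trimethoxyphenyl)dihydrofuran-2(3H)-one (trans lactone) | O1[C@H](c2cc(OC)c(OC)c(OC)c2)[C@H](CC1=O)C | intermediate
9 | hex-5-en-2-one | CC(=O)CCC=C | starting material
10 | lithium hexa-1,5-dien-2-olate (kinetic enolate of 9) | [Li+].C=C([O-])CCC=C | intermediate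
11 | 1-[(4S,5S)-2-hydroxy-4-methyl-5-(3,4,5-trimethoxyphenyl)tetrahydrofuran-2-yl]hex-5-en-2-one (hemiketal) | O1[C@H](c2cc(OC)c(OC)c(OC)c2)[C@H](CC1(O)CC(=O)CCC=C)C | intermediate
12 | (1E)-1-[(4S,5S)-4-methyl-5-(3,4,5-trimethoxyphenyl)dihydrofuran-2(3H)-ylidene]hex-5-en-2-one | C=CCCC(=O)/C=C1/O[C@H](c2cc(OC)c(OC)c(OC)c2)[C@H](C1)C | intermediate
13 | lithium α′-enolate of 12 (C5=C6–OLi, cross-conjugated dienolate) | [Li+].C=CCC=C([O-])/C=C1/O[C@H](c2cc(OC)c(OC)c(OC)c2)[C@H](C1)C | intermediate
14 | (3Z)-3-(hydroxymethylidene)-1-[(2E,4S,5S)-4-methyl-5-(3,4,5-trimethoxyphenyl)dihydrofuran-2(3H)-ylidene]hex-5-en-2-one | O/C=C(CC=C)\C(=O)/C=C1/O[C@H](c2cc(OC)c(OC)c(OC)c2)[C@H](C1)C | intermediate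
15 | (3E)-3-(methoxymethylidene)-1-[(2E,4S,5S)-4-methyl-5-(3,4,5-trimethoxyphenyl)dihydrofuran-2(3H)-ylidene]hex-5-en-2-one (precursor of the key step) | CO/C=C(CC=C)/C(=O)/C=C1/O[C@H](c2cc(OC)c(OC)c(OC)c2)[C@H](C1)C | intermediate
16 | potassium trienolate of 15 (C3a=C7a inside a (2S,3S)-2,3-dihydrofuran, C7=C6–OK, C5=C4–OMe) | [K+].CO/C=C(CC=C)/C([O-])=CC1O[C@H](c2cc(OC)c(OC)c(OC)c2)[C@H](C=1)C | intermediate
17 | potassium (2S,3S)-5-allyl-4-methoxy-3-methyl-2-(3,4,5-trimethoxyphenyl)-2,3,3a,4-tetrahydrobenzofuran-6-olate | [K+].C=CCC1=C([O-])C=C2O[C@H](c3cc(OC)c(OC)c(OC)c3)[C@H](C2C1OC)C | intermediate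
18 | (2S,3S)-5-allyl-3-methyl-2-(3,4,5-trimethoxyphenyl)-3,3a-dihydrobenzofuran-6(2H)-one | C=CCC1=CC2C(=CC1=O)O[C@H](c3cc(OC)c(OC)c(OC)c3)[C@H]2C | intermediate
19 | potassium (2S,3S)-5-allyl-3-methyl-2-(3,4,5-trimethoxyphenyl)-2,3-dihydrobenzofuran-6-olate | [K+].C=CCc1cc2c(cc1[O-])O[C@H](c1cc(OC)c(OC)c(OC)c1)[C@H]2C | intermediate
20 | (2S,3S)-5-allyl-3-methyl-2-(3,4,5-trimethoxyphenyl)-2,3-dihydrobenzofuran-6-ol | C=CCc1cc2c(cc1O)O[C@H](c1cc(OC)c(OC)c(OC)c1)[C@H]2C | target

Total step count: 7. Longest linear sequence: 7 (1 to 20).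

Steps most likely to fail

Risk 1 (step 7).
- What may go wrong: the trienolate may sit mainly in the extended geometry about C6–C7 and turn too slowly into the coiled one. Conjugate addition–elimination between two molecules, migration of the allyl double bond into conjugation, or plain return of the substrate could then overtake the closure.
- Fallback (known chemistry, ring B given up for a time): the route leaves at 14. Brief treatment with CF3CO2H in CH2Cl2 lets the C4 enol oxygen add to C7a with expulsion of O1, the usual acid cyclisation of a 1,3,5-tricarbonyl unit. This gives 5-allyl-2-[(2S,3S)-3-hydroxy-2-methyl-3-(3,4,5-trimethoxyphenyl)propyl]-4H-pyran-4-one F1.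
- Aqueous KOH opens the pyranone at C4 to the open chain (7S,8S)-2-allyl-8-hydroxy-7-methyl-3,5-dioxo-8-(3,4,5-trimethoxyphenyl)octanal F2. In the same flask F2 undergoes the classical C3a-to-C4 aldol aromatisation of a poly-β-carbonyl chain to 4-allyl-6-[(1S,2S)-1-hydroxy-1-(3,4,5-trimethoxyphenyl)propan-2-yl]benzene-1,3-diol F3.
- Catalytic TsOH·H2O in CH2Cl2 then ionises the benzylic alcohol, and the C7a hydroxyl captures the cation anti to the C3 methyl group. This is the known cyclodehydration to trans-2-aryl-3-methyl-2,3-dihydrobenzofurans. The untouched C3 centre re-sets C2, and the route comes back at 20.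

Risk 2 (step 4).
- What may go wrong: proton transfer from the first-formed adduct to the enolate, drift of the kinetic enolate to its internal regioisomer, and self-condensation of the ketone may stall the acylation.
- Fallback: the route leaves at 8. The lithium enolate of N-methoxy-N-methylacetamide (LiN(iPr)2, THF, −78 °C), which has only one enolisable site, adds to the lactone to give the hemiketal 2-[(4S,5S)-2-hydroxy-4-methyl-5-(3,4,5-trimethoxyphenyl)tetrahydrofuran-2-yl]-N-methoxy-N-methylacetamide F4.
- Catalytic TsOH·H2O dehydrates F4 to (2E)-N-methoxy-N-methyl-2-[(4S,5S)-4-methyl-5-(3,4,5-trimethoxyphenyl)dihydrofuran-2(3H)-ylidene]acetamide F5. CH2=CHCH2CH2MgBr (THF, 0 °C) converts this Weinreb amide into the ketone, so the route comes back at 12.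

Risk 3 (step 5).
- What may go wrong: competing removal of the γ hydrogen at C3a, formyl transfer to oxygen, and above all addition of the new enol oxygen to C7a with opening of ring B during quench and handling may erode the material.
- Fallback: the route leaves at 12. LiN(iPr)2 and then Me3SiCl (THF, −78 °C) trap the same α′ enolate as the 1-alkoxy-3-silyloxydiene, the C5=C6 trimethylsilyl enol ether of 12 F6.
- The dimethoxycarbenium ion from HC(OMe)3 and BF3·OEt2 (CH2Cl2, −78 °C, Mukaiyama-type reaction with an orthoester) alkylates F6 at C5. This gives the β-keto acetal 3-(dimethoxymethyl)-1-[(2E,4S,5S)-4-methyl-5-(3,4,5-trimethoxyphenyl)dihydrofuran-2(3H)-ylidene]hex-5-en-2-one F7.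
- DBU in warm toluene removes one methanol, the known passage from β-keto acetals to β-methoxy enones. The route comes back at 15 without ever forming the free hydroxymethylene ketone and without step 6.

Further compounds
F1 | step 7 | 5-allyl-2-[(2S,3S)-3-hydroxy-2-methyl-3-(3,4,5-trimethoxyphenyl)propyl]-4H-pyran-4-one | O[C@H](c1cc(OC)c(OC)c(OC)c1)[C@H](CC1=CC(=O)C(CC=C)=CO1)C
F2 | step 7 | (7S,8S)-2-allyl-8-hydroxy-7-methyl-3,5-dioxo-8-(3,4,5-trimethoxyphenyl)octanal | O[C@H](c1cc(OC)c(OC)c(OC)c1)[C@H](CC(=O)CC(=O)C(CC=C)C=O)C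
F3 | step 7 | 4-allyl-6-[(1S,2S)-1-hydroxy-1-(3,4,5-trimethoxyphenyl)propan-2-yl]benzene-1,3-diol | O[C@H](c1cc(OC)c(OC)c(OC)c1)[C@H](c1cc(CC=C)c(O)cc1O)C
F4 | step 4 | 2-[(4S,5S)-2-hydroxy-4-methyl-5-(3,4,5-trimethoxyphenyl)tetrahydrofuran-2-yl]-N-methoxy-N-methylacetamide | O1[C@H](c2cc(OC)c(OC)c(OC)c2)[C@H](CC1(O)CC(=O)N(C)OC)C
F5 | step 4 | (2E)-N-methoxy-N-methyl-2-[(4S,5S)-4-methyl-5-(3,4,5-trimethoxyphenyl)dihydrofuran-2(3H)-ylidene]acetamide | CON(C)C(=O)/C=C1/O[C@H](c2cc(OC)c(OC)c(OC)c2)[C@H](C1)C
F6 | step 5 | C5=C6 trimethylsilyl enol ether of 12, trimethyl({(1E)-1-[(4S,5S)-4-methyl-5-(3,4,5-trimethoxyphenyl)dihydrofuran-2(3H)-ylidene]hexa-2,5-dien-2-yl}oxy)silane | C=CCC=C(O[Si](C)(C)C)/C=C1/O[C@H](c2cc(OC)c(OC)c(OC)c2)[C@H](C1)C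
F7 | step 5 | 3-(dimethoxymethyl)-1-[(2E,4S,5S)-4-methyl-5-(3,4,5-trimethoxyphenyl)dihydrofuran-2(3H)-ylidene]hex-5-en-2-one | COC(OC)C(CC=C)C(=O)/C=C1/O[C@H](c2cc(OC)c(OC)c(OC)c2)[C@H](C1)C
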